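**Plan**
- Ring C is cut at O1–C2 and C2–C3 (one carbon from DMF dimethyl acetal) and at C4–C4a (aryllithium plus Weinreb amide), giving a ring B arylacetate and a resorcinol-derived ring A.
- The chroman is cut at its O–C(CH3)2 bond back to an ortho-prenyl phenol; ring B is then cut at C5'–C6' and unfolded to a 4-methoxy-6-methyl-2-pyranone.
- Enabling feature: ring B is a phloroglucinol with three different oxygens (C2'–OMe, C4'–O of the chroman, C6'–OH). The pyranone holds them as C4–OMe, the ring oxygen on C6 and the lactone carbonyl C2, and its 6-methyl carbon becomes C5'.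
- Forward order: pyranone ring (acetylacetone, prenyl bromide, CO2, methyl glyoxylate), ring B by Claisen folding, chroman ring, ketone link to ring A, ring C.
- Stereochemistry: the target has no stereocentre; only the cis arrangement across the enol ether double bond of the opened pyranone matters, and the lactone ring fixes it.

Key step: step 6

Remark: ring B positions are primed as in the isoflavone (C1' bonded to C3). 4-Bromoresorcinol is taken as the commercial source of ring A, and methyl glyoxylate is used as freshly depolymerised monomer.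

**Step 1**
Reactants: 1 acetylacetone; 2 prenyl bromide
Product: 3 3-(3-methylbut-2-en-1-yl)pentane-2,4-dione
Conditions: K2CO3, acetone, reflux (1 in 1.5-fold excess)
Reagents that add atoms: none
Why: SN2 C-alkylation of the doubly stabilised diketone enolate with an allylic bromide is standard, and the excess of 1 should limit dialkylation.

**Step 2**
Reactants: 3 3-(3-methylbut-2-en-1-yl)pentane-2,4-dione
Product: 5 4-(3-methylbut-2-en-1-yl)-3,5-dioxohexanoic acid, via dilithium dianion 4 (not isolated)
Conditions: LiN(i-Pr)2 (commercial solution, 2.2 equiv), THF, −78 → 0 °C; CO2 (g), −78 °C; cold 1 M HCl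
Reagents that add atoms: carbon dioxide, O=C=O
Why: Double deprotonation gives the 1,3-dianion 4, whose methyl-derived carbanion is the more nucleophilic site and is carboxylated by CO2 (dianion carboxylation of a 1,3-diketone); cold acidification should avoid decarboxylation.

**Step 3**
Reactants: 5 4-(3-methylbut-2-en-1-yl)-3,5-dioxohexanoic acid
Product: 6 4-hydroxy-6-methyl-5-(3-methylbut-2-en-1-yl)-2H-pyran-2-one
Conditions: Ac2O, rt; aq. NaHCO3 work-up, then acidify
Reagents that add atoms: none
Why: Cyclodehydration of a 3,5-dioxo acid to a 4-hydroxy-2-pyranone through the mixed anhydride (enol lactonisation) is classical, and Ac2O keeps strong acid away from the prenyl alkene.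

**Step 4**
Reactants: 6 4-hydroxy-6-methyl-5-(3-methylbut-2-en-1-yl)-2H-pyran-2-one; 7 methyl glyoxylate
Product: 9 methyl 2-[4-hydroxy-6-methyl-5-(3-methylbut-2-en-1-yl)-2-oxo-2H-pyran-3-yl]acetate, via alkylidene pyrandione 8 (not isolated)
Conditions: Hantzsch ester (diethyl 2,6-dimethyl-1,4-dihydropyridine-3,5-dicarboxylate, 1.1 equiv), L-proline (10 mol%), CH2Cl2, rt
Reagents that add atoms: none
Why: Knoevenagel condensation at C3, the only nucleophilic carbon of the hydroxypyranone, gives 8, which is reduced at once by conjugate hydride transfer from the Hantzsch ester (three-component reductive alkylation), so bis-adduct formation should be suppressed and the isolated alkene left alone.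

**Step 5**
Reactants: 9 methyl 2-[4-hydroxy-6-methyl-5-(3-methylbut-2-en-1-yl)-2-oxo-2H-pyran-3-yl]acetate
Product: 10 methyl 2-[4-methoxy-6-methyl-5-(3-methylbut-2-en-1-yl)-2-oxo-2H-pyran-3-yl]acetate
Conditions: Me2SO4 (1.2 equiv), K2CO3, acetone, reflux
Reagents that add atoms: dimethyl sulfate, COS(=O)(=O)OC
Why: O-Methylation with Me2SO4 and K2CO3 in acetone is the usual route to 4-methoxy-2-pyranones, the hard electrophile reacting at the C4 oxygen of the ambident anion.

**Step 6**
Reactants: 10 methyl 2-[4-methoxy-6-methyl-5-(3-methylbut-2-en-1-yl)-2-oxo-2H-pyran-3-yl]acetate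
Product: 13 methyl 2-[2,4-dihydroxy-6-methoxy-5-(3-methylbut-2-en-1-yl)phenyl]acetate, via open-chain keto diester 11 (not isolated), via cyclohexenedione 12 (not isolated)
Conditions: NaOMe (3 equiv), MeOH, reflux; then 1 M HCl, 0 °C
Reagents that add atoms: none
Why: Methoxide adds to the lactone carbonyl C2 of 10 and opens the enol lactone to 11, in which the C3=C4 enol ether double bond inherited from the ring keeps the new methyl ester and the acetyl-bearing carbon cis. Under the equilibrating alkoxide the methyl ketone enolate attacks that ester carbonyl in a 6-(enolexo)-exo-trig Claisen (Dieckmann-type) condensation, forming the C5'–C6' bond and carbocycle 12, which tautomerises to the phenoxide of 13. The closest known reaction is the base-induced isomerisation of 4-methoxy-6-methyl-2-pyranones to phloroglucinol monomethyl ethers, a biomimetic folding of a masked tri-β-carbonyl chain. No stereocentre is formed, and the centre at the prenyl-bearing carbon of 11 is erased on aromatisation. The step needs C-acylation at the methyl terminus to win over reclosure to the pyranone, over five-membered Dieckmann closure onto the side-chain ester and over aldol paths; these are reversible (the five-membered product has no hydrogen between its carbonyls), aromatisation to a phenoxide is not, and the side-chain ester can reach the methyl carbon only through a seven-membered ring. Because the methyl ether never leaves C4, ring B emerges with OMe between the two carbon substituents, the former lactone carbonyl as C6'–OH and the former ring oxygen as C4'–OH, the only hydroxyl ortho to the prenyl group.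

**Step 7**
Reactants: 13 methyl 2-[2,4-dihydroxy-6-methoxy-5-(3-methylbut-2-en-1-yl)phenyl]acetate
Product: 14 methyl 2-(7-hydroxy-5-methoxy-2,2-dimethylchroman-6-yl)acetate
Conditions: p-toluenesulfonic acid monohydrate (10 mol%), CH2Cl2, rt to 40 °C
Reagents that add atoms: none
Why: Protonation of the trisubstituted alkene gives a tertiary cation that is trapped by the only ortho phenol in a Markovnikov intramolecular hydroalkoxylation (6-endo closure) to the 2,2-dimethylchroman, and the mild temperature should keep the ortho-hydroxy arylacetate from lactonising.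

**Step 8**
Reactants: 14 methyl 2-(7-hydroxy-5-methoxy-2,2-dimethylchroman-6-yl)acetate
Product: 15 methyl 2-[7-(benzyloxy)-5-methoxy-2,2-dimethylchroman-6-yl]acetate
Conditions: BnBr, K2CO3, acetone, reflux
Reagents that add atoms: benzyl bromide, BrCc1ccccc1
Why: Williamson etherification of the single remaining phenol installs a group that survives the organometallic and acidic steps and is removed last under neutral conditions.

**Step 9**
Reactants: 15 methyl 2-[7-(benzyloxy)-5-methoxy-2,2-dimethylchroman-6-yl]acetate
Product: 16 2-[7-(benzyloxy)-5-methoxy-2,2-dimethylchroman-6-yl]-N-methoxy-N-methylacetamide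
Conditions: MeNH(OMe)·HCl (3 equiv), i-PrMgCl (6 equiv), THF, −20 → 0 °C
Reagents that add atoms: N,O-dimethylhydroxylamine hydrochloride, CNOC.Cl
Why: Aminolysis of the methyl ester by the chloromagnesium amide of N,O-dimethylhydroxylamine (Weinreb amide formation) is a standard one-step conversion that tolerates aryl ethers.

**Step 10**
Reactants: 17 4-bromoresorcinol
Product: 18 1-bromo-2,4-bis(methoxymethoxy)benzene
Conditions: MOMCl (2.5 equiv), i-Pr2NEt, CH2Cl2, 0 °C → rt
Reagents that add atoms: chloromethyl methyl ether, COCCl
Why: Double O-alkylation of the phenols with MOMCl and a hindered amine is routine MOM protection, and the ortho MOM group later stabilises the aryllithium.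

**Step 11**
Reactants: 18 1-bromo-2,4-bis(methoxymethoxy)benzene; 16 2-[7-(benzyloxy)-5-methoxy-2,2-dimethylchroman-6-yl]-N-methoxy-N-methylacetamide
Product: 20 2-[7-(benzyloxy)-5-methoxy-2,2-dimethylchroman-6-yl]-1-[2,4-bis(methoxymethoxy)phenyl]ethan-1-one, via aryllithium 19 (not isolated)
Conditions: 18 (1.5 equiv), n-BuLi (1.45 equiv), THF, −78 °C; then 16, −78 → −20 °C; aq. NH4Cl
Reagents that add atoms: none
Why: Bromine–lithium exchange gives the chelation-stabilised aryllithium 19, which adds once to the Weinreb amide (Weinreb ketone synthesis) because the chelated adduct lasts until the quench; this replaces a Lewis-acid Friedel–Crafts acylation of resorcinol, which the benzyl ether would not be expected to survive.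

**Step 12**
Reactants: 20 2-[7-(benzyloxy)-5-methoxy-2,2-dimethylchroman-6-yl]-1-[2,4-bis(methoxymethoxy)phenyl]ethan-1-one
Product: 22 3-[7-(benzyloxy)-5-methoxy-2,2-dimethylchroman-6-yl]-7-hydroxy-4H-chromen-4-one, via enaminone 21 (not isolated)
Conditions: Me2NCH(OMe)2, toluene, 100 °C; evaporate; HCl (3 M in MeOH), 50 °C
Reagents that add atoms: N,N-dimethylformamide dimethyl acetal, COC(OC)N(C)C
Why: Condensation of the ketone methylene with the amide acetal gives enaminone 21, and acid then removes both MOM groups so that the ortho phenol of ring A adds to the enaminone β-carbon and expels dimethylamine (6-endo addition–elimination, the enaminone route to chromones), while the benzyl ether keeps the ring B oxygen from competing.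

**Step 13**
Reactants: 22 3-[7-(benzyloxy)-5-methoxy-2,2-dimethylchroman-6-yl]-7-hydroxy-4H-chromen-4-one
Product: 23 glycyrrhizaisoflavone C, 7-hydroxy-3-(7-hydroxy-5-methoxy-2,2-dimethylchroman-6-yl)-4H-chromen-4-one
Conditions: H2 (1 atm), Pd/C (10% Pd on carbon), EtOAc–MeOH, rt
Reagents that add atoms: none
Why: Hydrogenolysis of the aryl benzyl ether over Pd/C should be faster than reduction of the chromone double bond and leaves the methyl ether and the chroman untouched.

**Compound list**
1 | acetylacetone (pentane-2,4-dione) | CC(=O)CC(C)=O | starting material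
2 | prenyl bromide (1-bromo-3-methylbut-2-ene) | CC(C)=CCBr | starting material
3 | 3-(3-methylbut-2-en-1-yl)pentane-2,4-dione | CC(=O)C(CC=C(C)C)C(C)=O | intermediate
4 | dilithium 1,3-dianion of 3 (O-lithium enolate, terminal C-lithium) | [Li]OC(C)=C(CC=C(C)C)C(=O)C[Li] | intermediate (not isolated)
5 | 4-(3-methylbut-2-en-1-yl)-3,5-dioxohexanoic acid (racemic, largely enolised) | CC(=O)C(CC=C(C)C)C(=O)CC(=O)O | intermediate
6 | 4-hydroxy-6-methyl-5-(3-methylbut-2-en-1-yl)-2H-pyran-2-one | Cc1oc(=O)cc(O)c1CC=C(C)C | intermediate
7 | methyl glyoxylate | COC(=O)C=O | starting material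
8 | methyl 2-[6-methyl-5-(3-methylbut-2-en-1-yl)-2,4-dioxo-2H-pyran-3(4H)-ylidene]acetate (alkene geometry not fixed) | COC(=O)C=C1C(=O)OC(C)=C(CC=C(C)C)C1=O | intermediate (not isolated)
9 | methyl 2-[4-hydroxy-6-methyl-5-(3-methylbut-2-en-1-yl)-2-oxo-2H-pyran-3-yl]acetate | COC(=O)Cc1c(O)c(CC=C(C)C)c(C)oc1=O | intermediate
10 | methyl 2-[4-methoxy-6-methyl-5-(3-methylbut-2-en-1-yl)-2-oxo-2H-pyran-3-yl]acetate | COC(=O)Cc1c(OC)c(CC=C(C)C)c(C)oc1=O | intermediate
11 | dimethyl (E)-2-[2-acetyl-1-methoxy-5-methylhex-4-en-1-ylidene]butanedioate (racemic) | COC(=O)C/C(C(=O)OC)=C(\OC)C(CC=C(C)C)C(C)=O | intermediate (not isolated)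
12 | methyl 2-[2-methoxy-3-(3-methylbut-2-en-1-yl)-4,6-dioxocyclohex-1-en-1-yl]acetate (racemic) | COC(=O)CC1=C(OC)C(CC=C(C)C)C(=O)CC1=O | intermediate (not isolated)
13 | methyl 2-[2,4-dihydroxy-6-methoxy-5-(3-methylbut-2-en-1-yl)phenyl]acetate | COC(=O)Cc1c(O)cc(O)c(CC=C(C)C)c1OC | intermediate
14 | methyl 2-(7-hydroxy-5-methoxy-2,2-dimethylchroman-6-yl)acetate | COC(=O)Cc1c(O)cc2OC(C)(C)CCc2c1OC | intermediate
15 | methyl 2-[7-(benzyloxy)-5-methoxy-2,2-dimethylchroman-6-yl]acetate | COC(=O)Cc1c(OCc2ccccc2)cc2OC(C)(C)CCc2c1OC | intermediate
16 | 2-[7-(benzyloxy)-5-methoxy-2,2-dimethylchroman-6-yl]-N-methoxy-N-methylacetamide | CON(C)C(=O)Cc1c(OCc2ccccc2)cc2OC(C)(C)CCc2c1OC | intermediate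
17 | 4-bromoresorcinol (4-bromobenzene-1,3-diol) | Oc1ccc(Br)c(O)c1 | starting material
18 | 1-bromo-2,4-bis(methoxymethoxy)benzene | COCOc1ccc(Br)c(OCOC)c1 | intermediate
19 | [2,4-bis(methoxymethoxy)phenyl]lithium | [Li]c1ccc(OCOC)cc1OCOC | intermediate (not isolated)
20 | 2-[7-(benzyloxy)-5-methoxy-2,2-dimethylchroman-6-yl]-1-[2,4-bis(methoxymethoxy)phenyl]ethan-1-one | COCOc1ccc(C(=O)Cc2c(OCc3ccccc3)cc3OC(C)(C)CCc3c2OC)c(OCOC)c1 | intermediate
21 | 2-[7-(benzyloxy)-5-methoxy-2,2-dimethylchroman-6-yl]-1-[2,4-bis(methoxymethoxy)phenyl]-3-(dimethylamino)prop-2-en-1-one (push–pull alkene, geometry not fixed) | COCOc1ccc(C(=O)C(=CN(C)C)c2c(OCc3ccccc3)cc3OC(C)(C)CCc3c2OC)c(OCOC)c1 | intermediate (not isolated)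
22 | 3-[7-(benzyloxy)-5-methoxy-2,2-dimethylchroman-6-yl]-7-hydroxy-4H-chromen-4-one | COc1c2c(cc(OCc3ccccc3)c1-c1coc3cc(O)ccc3c1=O)OC(C)(C)CC2 | intermediate
23 | glycyrrhizaisoflavone C, 7-hydroxy-3-(7-hydroxy-5-methoxy-2,2-dimethylchroman-6-yl)-4H-chromen-4-one | COc1c2c(cc(O)c1-c1coc3cc(O)ccc3c1=O)OC(C)(C)CC2 | target

**Count**
Total steps: 13. Longest linear sequence: 12 steps (steps 1 to 9, then 11 to 13); step 10 is a one-step branch.

**Steps most likely to fail**

Step 6. Under equilibrating methoxide the opened chain may reclose to the pyranone, or be held in reversible side condensations, faster than the weakly populated methyl ketone enolate acylates, so conversion could stall. The fallback sets out from pyranone 10 and returns at 13, separating ring opening from bond formation and generating the nucleophile irreversibly. Pyranone 10 would be opened with one equivalent of NaOMe in MeOH at 0 °C and quenched with AcOH, and the open-chain keto diester 11 isolated. Treatment of 11 with LiN(i-Pr)2 (2.5 equiv) in THF at −78 → 0 °C should remove first the doubly activated methine hydrogen and then a methyl hydrogen. The terminal carbanion of the resulting dianion closes on the cis ester, and acid work-up gives 13. This detour makes no compound outside the list (F0).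

Step 11. Proton transfer from the methylene of the Weinreb amide to the aryllithium may compete with addition, returning amide and arene. The fallback sets out from ester 15 and returns at ketone 20. Reduction of 15 with i-Bu2AlH (1.1 equiv) in toluene at −78 °C should give 2-[7-(benzyloxy)-5-methoxy-2,2-dimethylchroman-6-yl]acetaldehyde F1. Addition of F1 at −78 °C to aryllithium 19 (made from 18 as in step 11) should give 2-[7-(benzyloxy)-5-methoxy-2,2-dimethylchroman-6-yl]-1-[2,4-bis(methoxymethoxy)phenyl]ethan-1-ol F2, since addition to an aldehyde outruns enolisation. Oxidation of F2 with Dess–Martin periodinane in CH2Cl2 then gives 20.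

Step 12. Condensation at the methylene flanked by the doubly ortho-substituted ring B may be slow, and prolonged heating could cause loss of MOM groups and decomposition before the enaminone forms. The fallback sets out from 20 and returns at 22. HCl in MeOH at rt would remove both MOM groups to give 2-[7-(benzyloxy)-5-methoxy-2,2-dimethylchroman-6-yl]-1-(2,4-dihydroxyphenyl)ethan-1-one F3, whose benzyl ether still blocks the ring B oxygen. Heating F3 with triethyl orthoformate, pyridine and a little piperidine (the classical orthoformate closure of 2-hydroxydeoxybenzoins) would insert C2 and give 22.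

**Further compounds**
F0 | step 6 | none | none
F1 | step 11 | 2-[7-(benzyloxy)-5-methoxy-2,2-dimethylchroman-6-yl]acetaldehyde | O=CCc1c(OCc2ccccc2)cc2OC(C)(C)CCc2c1OC
F2 | step 11 | 2-[7-(benzyloxy)-5-methoxy-2,2-dimethylchroman-6-yl]-1-[2,4-bis(methoxymethoxy)phenyl]ethan-1-ol (racemic) | COCOc1ccc(C(O)Cc2c(OCc3ccccc3)cc3OC(C)(C)CCc3c2OC)c(OCOC)c1
F3 | step 12 | 2-[7-(benzyloxy)-5-methoxy-2,2-dimethylchroman-6-yl]-1-(2,4-dihydroxyphenyl)ethan-1-one | Oc1ccc(C(=O)Cc2c(OCc3ccccc3)cc3OC(C)(C)CCc3c2OC)c(O)c1
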